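Compound numbers 1–16 are those of the compound list after the steps. Flavone numbering (O1, C2, C3, C4, C4a, C5–C8, C8a) is used for the target and carried back to its open-chain precursors.

## Analysis of the target

The target 16 is a flavonol: a 4H-chromen-4-one in which ring A (C4a, C5–C8, C8a) is fused to the pyranone ring C (O1, C2, C3, C4), with ring B, a 4-methoxyphenyl group, on C2. It has no stereocentre and no stereogenic double bond, since the prenyl alkene ends in two identical methyl groups. The problem is therefore one of oxidation pattern and of telling oxygens apart. Ring A carries three oxygens in a 1,3,5 relationship with three different roles: O1 is a ring C atom, O5 is a free phenol chelated to the C4 carbonyl, and O7 bears the 3-methylbut-2-enyl group; C3 carries a free enolic hydroxyl. The sensitive parts are the aryl prenyl ether and the 3-hydroxy-4-pyranone. The ether ionises in acid, is an allyl donor towards zerovalent palladium, is attacked by alkyllithiums and rearranges to carbon on heating; the hydroxypyranone is degraded by air in base. The synthesis is hard because C3 must arrive already oxygenated, so that nothing is oxidised late next to the prenyl alkene, and because O7 must be distinguished from O5 and O3. The strategy rests on C4, a carbonyl carbon bonded to C4a and to the oxygenated C3, with C4a lying between two oxygen-bearing carbons (C5 and C8a) that are equivalent before ring C is closed. C4 can therefore be brought in as carbon monoxide 9 between a 2,6-dioxygenated aryl iodide, symmetric about its C–I axis, and the enolate carbon of an α-alkoxy aryl ketone; either ortho oxygen can later become O1.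

## Retrosynthetic reasoning

**Prenyl ether, 16 to 14 and 15.** The first cut is the O7–CH2 bond, which leads back to the trihydroxyflavone 14 and the allylic bromide 15. Attaching the prenyl group before the coupling would expose an allylic aryl ether to three operations it may not survive. It would meet a palladium catalyst in the presence of the soft 1,3-diketone enolate that the coupling itself produces (allylic substitution), the acid needed for deprotection and ring closure, and the strong base used to metalate ring A. Cutting here lets all three ring A oxygens stay identical until ring C exists. The forward step must alkylate one hydroxyl of three, and ring closure is what makes them different: the 7-hydroxyl is conjugated with the C4 carbonyl and is the most acidic, the 5-hydroxyl is locked in a hydrogen bond to that carbonyl, and the 3-hydroxyl is a weaker, also hydrogen-bonded enol.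

**Ring C, 14 to 11.** Ring C is opened at O1–C2 and the four hydroxyls (O3, O5, O7 and the oxygen that becomes O1) are masked as methoxymethyl ethers, giving the open 2-alkoxy-1,3-diketone 11. The cut is made at O1–C2 because the forward reaction is then a cyclodehydration that only has to follow loss of the acetals. The two ortho oxygens of 11 are equivalent, so closure can give one flavonol only. The same acid should remove all four acetals, passing through the free diketone 12 and the six-membered hemiketal 13 on the way to the aromatic pyranone.

**The two bonds at C4, 11 to 4, 8 and 9.** In 11 both bonds to C4 are cut, C4a–C4 and C3–C4, giving the aryl iodide 4, the α-alkoxy ketone 8 and carbon monoxide 9. C4 is the one carbon of the C6–C3–C6 chain whose removal leaves two fragments that are each made in two steps and need no regiochemical decision. The ring A fragment is a symmetric iodide, and the other fragment brings C2, C3 with its oxygen, and ring B. Cutting C2–C3 instead would need an acyl group to be placed on ring A beforehand. The forward reaction must insert 9 into the aryl–palladium bond before any direct arylation of the enolate, and must then acylate the magnesium enolate 10 at carbon and not at oxygen.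

**Aryl iodide, 4 to 2 to 1.** The C–I bond of 4 is cut to the aryllithium 3 and so to the tris-ether 2, which comes from the triol 1 by exhaustive protection. The acetal groups do three jobs: they protect, they direct the metalation, and they leave in the ring-closing step. Because 2 has threefold symmetry, every ring hydrogen lies between two acetal oxygens and only one site of lithiation exists.

**Ketone, 8 to 7 to 5.** The acetal C–O bond of 8 is cut to the α-hydroxy ketone 7, and the C–O bond at the α-carbon of 7 to the bromo ketone 5. The oxygen is introduced as an oxygen nucleophile displacing bromide, by way of the ester 6, so that C3 is at the flavonol oxidation level from the start.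

## Alternatives that were turned down

**Alternative 1:** Ring C is cut at C4–C4a and O1–C2, leading back to unprotected 1 and ethyl 2-(benzoyloxy)-3-(4-methoxyphenyl)-3-oxopropanoate (A1).
- Forward key step: A1 is heated with 1 well above 200 °C. It loses its ester alcohol to give the aroylketene A2, which acylates a ring carbon of 1; the neighbouring hydroxyl then closes onto the aryl ketone with dehydration to give the 3-O-benzoyl flavonol A3.
- For: one operation forms two bonds and ring C with no protecting group on ring A, and the symmetry of 1 leaves one regiochemical outcome. A3 has O3 masked, so the later alkylation with 15 competes only with the chelated 5-hydroxyl. On this point, and on step count (about five steps), this alternative is stronger than the chosen route, in which O3 is free in 14.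
- Against: the ketene must form from an α-acyloxy β-keto ester under pyrolysis conditions. There the benzoate can migrate to the enol oxygen or to a phenol of 1. The reverse orientation (phenol on the ester, ring carbon on the ketone) gives an isomeric 4-arylcoumarin. The product still has two nucleophilic ring carbons that more A2 can acylate.
- Comparison: the chosen strategy forms the C4 bonds at about 80 °C at a carbon fixed by the iodine atom, so neither a coumarin isomer nor polyacylation can arise, and every intermediate can be isolated.

**Alternative 2:** Three bonds are cut, C8a–O1, C4a–C4 and O1–C2, leading to the ortho-silyl aryl triflate A4 and cesium 3-(4-methoxyphenyl)prop-2-ynoate (A6).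
- Forward key step: a fluoride source releases the aryne A5 from A4. The carboxylate oxygen of A6 adds at the aryne carbon remote from the acetal-bearing carbon (the future C8a), the aryl anion at C4a takes the acyl group, and the resulting phenoxide ynone closes ring C to give the flavone A7.
- For: it makes three bonds and the ring in one mild operation. It is stronger than the chosen route in bonds formed per step and in closing ring C within the key step.
- Against: A7 carries hydrogen at C3. The flavonol oxygen would have to be introduced late, next to a prenyl alkene that epoxidising reagents attack and a prenyl ether that strong bases threaten. A4 needs three different oxygen substituents on one ring plus the silyl and triflate groups, which means five or six steps from 1 with a statistical differentiation. Closure of the ynone to an aurone (five-membered ring) can compete with the six-membered mode.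
- Comparison: the chosen strategy carries the C3 oxygen from the start in 8 and reaches its arene partner 4 in two steps from 1 without differentiating any oxygen.

**Alternative 3:** Ring C is cut at C4–C4a only, leading to the acid A8, racemic (2R*,3R*)-2-acetoxy-3-[3,5-bis(benzyloxy)phenoxy]-3-(4-methoxyphenyl)propanoic acid.
- Forward key step: activation of A8 as a mixed anhydride brings about intramolecular Friedel–Crafts acylation ortho to the ether oxygen, closing ring C as the trans-flavanonol acetate A9.
- For: an intramolecular acylation of a 1,3,5-trioxygenated ring through a six-membered transition state is very dependable, and the two ortho positions are equivalent. On certainty of the key bond formation this alternative is stronger than the chosen route.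
- Against: A9 contains two stereocentres that the target lacks and is two hydrogens too rich, so a late dehydrogenation across C2–C3 is needed. The benzyl ethers must be removed by hydrogenolysis before 15 can be introduced, so the same O7-selective alkylation of 14 is needed at the end anyway. A8 takes about five steps, among them an epoxide opening at a benzylic carbon and an ester hydrolysis that must spare the acetate. The total is nine or ten steps.
- Comparison: the chosen strategy accepts a less certain bond formation but reaches the flavonol oxidation level directly, in seven steps, with no redox adjustment and no stereochemistry to create and then destroy.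

Key step: step 5

Remark: 1 is used in its anhydrous form, and carbon monoxide is counted as a numbered reactant because it supplies C4.

## Route

**Step 1**
Reactants: 1 phloroglucinol (benzene-1,3,5-triol)
Product: 2 1,3,5-tris(methoxymethoxy)benzene
Conditions: MOMCl (3.6 equiv), i-Pr2NEt (4.5 equiv), DMF, 0 °C to rt
Reagents that add atoms: chloromethyl methyl ether (MOMCl), COCCl
Why: Exhaustive O-alkylation of the three phenols (Williamson-type acetal formation); the hard electrophile reacts at oxygen and not at ring carbon, and a threefold symmetric triol poses no selectivity question.

**Step 2**
Reactants: 2 1,3,5-tris(methoxymethoxy)benzene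
Product: 4 2-iodo-1,3,5-tris(methoxymethoxy)benzene, via aryllithium 3 (not isolated)
Conditions: n-BuLi (1.1 equiv), THF, 0 °C; then I2 (1.2 equiv), THF, −78 °C to rt; aq Na2S2O3 work-up
Reagents that add atoms: iodine, II
Why: Directed ortho-metalation: every ring hydrogen lies between two acetal ethers whose oxygens hold lithium, so deprotonation is fast and, the three sites being equivalent, gives a single aryllithium 3. Iodinolysis of the C–Li bond then places iodine at that carbon.

**Step 3**
Reactants: 5 2-bromo-1-(4-methoxyphenyl)ethanone
Product: 7 2-hydroxy-1-(4-methoxyphenyl)ethanone, via formate ester 6 (not isolated)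
Conditions: HCO2Na (3 equiv), EtOH/H2O (4:1), reflux
Reagents that add atoms: sodium formate, [Na+].[O-]C=O
Why: SN2 displacement of the activated α-bromide by formate, followed by hydrolysis of the labile formate ester 6 in the same pot. Formate is nucleophilic but barely basic, so aldol and Favorskii-type reactions of the bromo ketone should not compete.

**Step 4**
Reactants: 7 2-hydroxy-1-(4-methoxyphenyl)ethanone
Product: 8 2-(methoxymethoxy)-1-(4-methoxyphenyl)ethanone
Conditions: MOMCl (1.5 equiv), i-Pr2NEt (2 equiv), CH2Cl2, 0 °C to rt
Reagents that add atoms: chloromethyl methyl ether (MOMCl), COCCl
Why: Standard methoxymethylation of a primary alcohol; the hindered amine at low temperature should leave the α-ketol unenolised, and the acetal later serves as a chelating group for magnesium.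

**Step 5**
Reactants: 4 2-iodo-1,3,5-tris(methoxymethoxy)benzene; 8 2-(methoxymethoxy)-1-(4-methoxyphenyl)ethanone (1.5 equiv); 9 carbon monoxide
Product: 11 2-(methoxymethoxy)-3-(4-methoxyphenyl)-1-[2,4,6-tris(methoxymethoxy)phenyl]propane-1,3-dione (racemic), via magnesium enolate 10 (not isolated)
Conditions: CO (1 atm), Pd(OAc)2 (5 mol %), Xantphos (7.5 mol %), MgCl2 (2 equiv), Et3N (4 equiv), 1,4-dioxane, 80 °C; aq NH4Cl work-up
Reagents that add atoms: none
Why: Pd(OAc)2 is reduced in the flask to zerovalent palladium, which adds oxidatively to the C–I bond of 4; CO then inserts to give the 2,4,6-tris(methoxymethoxy)benzoyl palladium iodide. MgCl2 and Et3N enolise 8 under soft conditions, the ketone oxygen and the α-oxygen chelating magnesium, to the Z-enolate 10, which replaces iodide on palladium; C–C reductive elimination gives 11 with the new bonds C4a–C4 and C3–C4. The closest known reaction type is the palladium-catalysed carbonylative α-arylation of ketones to 1,3-diketones, together with the MgCl2/Et3N protocol used for more acidic carbonyl pronucleophiles. No ring is closed. The one new stereocentre, the carbon between the two carbonyls, forms racemic with no control and is erased in step 6. Carbonylation must outrun direct α-arylation: the two ortho substituents should speed migratory insertion of CO, the wide-bite-angle ligand favours the acyl pathway, and the weak base keeps the enolate concentration low. Acylation must occur at carbon: the chelated magnesium enolate reacts through carbon, and the product stays bound as a magnesium diketonate, which shields it from a second acylation and from retro-Claisen cleavage. Neither partner carries an allylic ether or a free phenol, so nothing else in the molecule is open to zerovalent palladium.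

**Step 6**
Reactants: 11 2-(methoxymethoxy)-3-(4-methoxyphenyl)-1-[2,4,6-tris(methoxymethoxy)phenyl]propane-1,3-dione
Product: 14 3,5,7-trihydroxy-2-(4-methoxyphenyl)chromen-4-one (kaempferide), via tetrahydroxy diketone 12 (not isolated), via cyclic hemiketal 13 (not isolated)
Conditions: 3 M aq HCl/MeOH (1:4), 55 °C
Reagents that add atoms: none
Why: Acid-catalysed acetal exchange removes the four methoxymethyl groups; a freed ortho phenol adds to the 4-methoxybenzoyl carbonyl (6-exo-trig) and the hemiketal 13 dehydrates to the aromatic 4-pyranone, the thermodynamic sink. The two ortho oxygens are equivalent, so only one flavonol can form. Ring closure may begin before the last acetal is lost, which changes nothing in the outcome.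

**Step 7**
Reactants: 14 3,5,7-trihydroxy-2-(4-methoxyphenyl)chromen-4-one; 15 1-bromo-3-methylbut-2-ene (prenyl bromide, 1.05 equiv)
Product: 16 3,5-dihydroxy-2-(4-methoxyphenyl)-7-(3-methylbut-2-enyloxy)chromen-4-one
Conditions: K2CO3 (1.1 equiv), acetone, rt, under argon
Reagents that add atoms: none
Why: Williamson ether synthesis at the most acidic hydroxyl: the 7-hydroxyl is a vinylogous carboxylic acid through the C4 carbonyl and is the one deprotonated by carbonate, while the 5-hydroxyl is chelated to C4=O and the 3-hydroxyl is a weaker, hydrogen-bonded enol. One equivalent of base and halide at room temperature should hold the reaction at the mono-ether, and exclusion of air protects the 3-hydroxypyranone in base.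

## Compound list

1 | phloroglucinol (benzene-1,3,5-triol) | Oc1cc(O)cc(O)c1 | starting material
2 | 1,3,5-tris(methoxymethoxy)benzene | COCOc1cc(OCOC)cc(OCOC)c1 | intermediate
3 | [2,4,6-tris(methoxymethoxy)phenyl]lithium | [Li]c1c(OCOC)cc(OCOC)cc1OCOC | intermediate (not isolated)
4 | 2-iodo-1,3,5-tris(methoxymethoxy)benzene | COCOc1cc(OCOC)cc(OCOC)c1I | intermediate
5 | 2-bromo-1-(4-methoxyphenyl)ethanone | COc1ccc(C(=O)CBr)cc1 | starting material
6 | 2-(4-methoxyphenyl)-2-oxoethyl formate | COc1ccc(C(=O)COC=O)cc1 | intermediate (not isolated)
7 | 2-hydroxy-1-(4-methoxyphenyl)ethanone | COc1ccc(C(=O)CO)cc1 | intermediate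
8 | 2-(methoxymethoxy)-1-(4-methoxyphenyl)ethanone | COCOCC(=O)c1ccc(OC)cc1 | intermediate
9 | carbon monoxide | [C-]#[O+] | starting material
10 | chloromagnesium (Z)-2-(methoxymethoxy)-1-(4-methoxyphenyl)ethenolate, the chelated enolate of 8 | COCO/C=C(\O[Mg]Cl)c1ccc(OC)cc1 | intermediate (not isolated)
11 | 2-(methoxymethoxy)-3-(4-methoxyphenyl)-1-[2,4,6-tris(methoxymethoxy)phenyl]propane-1,3-dione, racemic and enolisable | COCOc1cc(OCOC)cc(OCOC)c1C(=O)C(OCOC)C(=O)c1ccc(OC)cc1 | intermediate
12 | 2-hydroxy-3-(4-methoxyphenyl)-1-(2,4,6-trihydroxyphenyl)propane-1,3-dione, racemic | COc1ccc(C(=O)C(O)C(=O)c2c(O)cc(O)cc2O)cc1 | intermediate (not isolated)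
13 | 2,3,5,7-tetrahydroxy-2-(4-methoxyphenyl)-2,3-dihydrochromen-4-one, mixture of racemic diastereomers | COc1ccc(C2(O)Oc3cc(O)cc(O)c3C(=O)C2O)cc1 | intermediate (not isolated)
14 | 3,5,7-trihydroxy-2-(4-methoxyphenyl)chromen-4-one (kaempferide) | COc1ccc(-c2oc3cc(O)cc(O)c3c(=O)c2O)cc1 | intermediate
15 | 1-bromo-3-methylbut-2-ene (prenyl bromide) | CC(C)=CCBr | starting material
16 | 3,5-dihydroxy-2-(4-methoxyphenyl)-7-(3-methylbut-2-enyloxy)chromen-4-one | COc1ccc(-c2oc3cc(OCC=C(C)C)cc(O)c3c(=O)c2O)cc1 | target

## Step count and least certain steps

Total: 7 steps. Longest linear sequence: 5 steps (steps 1, 2, 5, 6, 7); the ketone branch (steps 3 and 4) joins at step 5.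

**Step 5 (key step).** The most likely failure is slow capture of the hindered 2,6-disubstituted aroyl palladium intermediate by an enolate that is present only in low concentration, because a mono-ketone is enolised much less readily by MgCl2/Et3N than a 1,3-dicarbonyl compound. The acyl complex would then be diverted by hydrolysis or reduction, or the catalyst would decompose. The fallback makes the same diketone without palladium, from a preformed acid derivative. It sets out from 2: lithiation as in step 2 gives 3, which is carboxylated with CO2 to 2,4,6-tris(methoxymethoxy)benzoic acid F1. Carbonyldiimidazole in THF converts F1 into (1H-imidazol-1-yl)[2,4,6-tris(methoxymethoxy)phenyl]methanone F2. The lithium enolate of 8 (LiN(SiMe3)2, two equivalents, THF, −78 to 0 °C) is then C-acylated by F2 in a crossed Claisen condensation, and the route is rejoined at 11.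

**Step 7.** The most likely failure is over-alkylation at O3, since the acidity gap between the 7- and 3-hydroxyls is finite, along with some C-prenylation of the electron-rich ring A phenoxide at C6 or C8. The fallback replaces selection by acidity with a protecting-group sequence. It sets out from 14: Ac2O and pyridine give 2-(4-methoxyphenyl)-4-oxochromene-3,5,7-triyl triacetate F3. PhSH and imidazole in N-methylpyrrolidone cleave only the ester of the most acidic phenol, giving 7-hydroxy-2-(4-methoxyphenyl)-4-oxochromene-3,5-diyl diacetate F4. Mitsunobu etherification with 3-methylbut-2-en-1-ol (PPh3, diisopropyl azodicarboxylate, THF, 0 °C) gives 2-(4-methoxyphenyl)-7-(3-methylbut-2-enyloxy)-4-oxochromene-3,5-diyl diacetate F5. K2CO3 in MeOH at 0 °C removes both acetates, and the route is rejoined at 16.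

**Step 6.** The most likely failure is solvolytic cleavage of the α-oxygenated 1,3-diketone in hot acidic methanol, by retro-Claisen fragmentation or protodeacylation of the very electron-rich ring, before the ring has closed; incomplete loss of the acetal at O3 is the second concern. The fallback separates deprotection from ring closure. It sets out from 11: Me3SiBr in CH2Cl2 at −30 to 0 °C, followed by aqueous NaHCO3, cleaves the acetals without a nucleophilic solvent and gives 12, isolated in equilibrium with 13. Catalytic p-TsOH in toluene at 80 °C with removal of water then effects the cyclodehydration, and the route is rejoined at 14. This fallback makes no compound that the list lacks (none, F0).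

**Step 2.** The most likely failure is incomplete or double metalation, leading to a mixture of unreacted 2, 4 and a di-iodide that is hard to separate; the electron-rich iodide is also sensitive to light and acid. The fallback replaces metalation by electrophilic aromatic substitution. It sets out from 2: one equivalent of N-iodosuccinimide in MeCN at 0 °C in the dark iodinates the activated ring, all three positions being equivalent, and the route is rejoined at 4. This fallback makes no compound that the list lacks (none, F0).

## Further compounds

F1 | step 5 | 2,4,6-tris(methoxymethoxy)benzoic acid | COCOc1cc(OCOC)cc(OCOC)c1C(=O)O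
F2 | step 5 | (1H-imidazol-1-yl)[2,4,6-tris(methoxymethoxy)phenyl]methanone | COCOc1cc(OCOC)cc(OCOC)c1C(=O)n1ccnc1
F3 | step 7 | 2-(4-methoxyphenyl)-4-oxochromene-3,5,7-triyl triacetate | COc1ccc(-c2oc3cc(OC(C)=O)cc(OC(C)=O)c3c(=O)c2OC(C)=O)cc1
F4 | step 7 | 7-hydroxy-2-(4-methoxyphenyl)-4-oxochromene-3,5-diyl diacetate | COc1ccc(-c2oc3cc(O)cc(OC(C)=O)c3c(=O)c2OC(C)=O)cc1
F5 | step 7 | 2-(4-methoxyphenyl)-7-(3-methylbut-2-enyloxy)-4-oxochromene-3,5-diyl diacetate | COc1ccc(-c2oc3cc(OCC=C(C)C)cc(OC(C)=O)c3c(=O)c2OC(C)=O)cc1
F0 | step 6 | none | none
F0 | step 2 | none | none
A1 | alternative 1 | ethyl 2-(benzoyloxy)-3-(4-methoxyphenyl)-3-oxopropanoate | CCOC(=O)C(OC(=O)c1ccccc1)C(=O)c1ccc(OC)cc1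
A2 | alternative 1 | [1-(4-methoxyphenyl)-1,3-dioxoprop-2-en-2-yl] benzoate (aroylketene) | COc1ccc(cc1)C(=O)C(OC(=O)c1ccccc1)=C=O
A3 | alternative 1 | 5,7-dihydroxy-2-(4-methoxyphenyl)-4-oxochromen-3-yl benzoate | COc1ccc(-c2oc3cc(O)cc(O)c3c(=O)c2OC(=O)c2ccccc2)cc1
A4 | alternative 2 | [3-(methoxymethoxy)-5-(3-methylbut-2-enyloxy)-2-(trimethylsilyl)phenyl] trifluoromethanesulfonate | COCOc1cc(OCC=C(C)C)cc(OS(=O)(=O)C(F)(F)F)c1[Si](C)(C)C
A5 | alternative 2 | 1-(methoxymethoxy)-5-(3-methylbut-2-enyloxy)-2,3-didehydrobenzene (aryne) | COCOC1=CC(OCC=C(C)C)=CC#C1
A6 | alternative 2 | cesium 3-(4-methoxyphenyl)prop-2-ynoate | [Cs+].[O-]C(=O)C#Cc1ccc(OC)cc1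
A7 | alternative 2 | 5-(methoxymethoxy)-2-(4-methoxyphenyl)-7-(3-methylbut-2-enyloxy)chromen-4-one | COCOc1cc(OCC=C(C)C)cc2oc(-c3ccc(OC)cc3)cc(=O)c12
A8 | alternative 3 | (2R*,3R*)-2-acetoxy-3-[3,5-bis(benzyloxy)phenoxy]-3-(4-methoxyphenyl)propanoic acid, racemic, one enantiomer drawn | OC(=O)[C@@H]([C@H](Oc1cc(OCc2ccccc2)cc(OCc2ccccc2)c1)c1ccc(OC)cc1)OC(C)=O
A9 | alternative 3 | trans-3-acetoxy-5,7-bis(benzyloxy)-2-(4-methoxyphenyl)chroman-4-one, racemic, (2R,3R) enantiomer drawn | COc1ccc([C@H]2Oc3cc(OCc4ccccc4)cc(OCc4ccccc4)c3C(=O)[C@@H]2OC(C)=O)cc1
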